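**Plan**

- Retrosynthetic cuts, in order: the C5 methyl ether and the isopropyl ether on the benzyl arene; the C2–phenyl bond (back to a chromone); O1–C2, C2–C3 and C4–C4a of ring C (back to a phenol); the C4a–C8a bond of ring A (back to a cyclobutenone); the bonds from the four-membered ring to the methoxyvinyl and benzyl groups (back to dimethyl squarate).
- What makes the key step possible: in ring A the atoms C8a (O), C8 (benzyl), C7 (OMe) and C6 (OMe) can be the four ring carbons of a squarate ester, and C5 (O) with C4a (H) the two carbons of an α-methoxyvinyl group.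
- Forward order: the benzyl arene is joined to dimethyl squarate, the methoxyvinyl group is added, ring A is formed by thermolysis, ring C is annulated as a chromone, the phenyl ring is attached at C2, and the two protecting ethers are cleaved.
- Stereochemistry: C2 is the only stereocentre; it is set as S by a rhodium-catalysed asymmetric conjugate addition of phenylboronic acid to the chromone, and the only later step is non-basic so that retro-oxa-Michael scrambling is avoided.

Key step: step 7

Assumption: (S)-MeO-F12-BIPHEP, i.e. (S)-6,6'-dimethoxy-2,2'-bis[bis(3,4,5-trifluorophenyl)phosphino]biphenyl, is taken to deliver phenyl to the C2 face that gives the 2S flavanone, by analogy with (S)-BINAP/rhodium additions to cyclic enones; if a model chromone shows the opposite sense, the (R) ligand is used with no other change.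

**Route**

Step 1
Reactants: 1 2-hydroxy-5-methoxybenzaldehyde
Product: 2 2-isopropoxy-5-methoxybenzaldehyde
Conditions: 2-bromopropane, K2CO3, DMF, 60 °C
Reagents that add atoms: 2-bromopropane, CC(C)Br
Why: Williamson ether synthesis on the phenoxide is routine for salicylaldehydes, and the isopropyl ether is chosen because it should tolerate the organometallic, thermal and boron trifluoride steps yet is cleaved by BCl3 together with the C5 methyl ether at the end.

Step 2
Reactants: 2 2-isopropoxy-5-methoxybenzaldehyde
Product: 3 (2-isopropoxy-5-methoxyphenyl)methanol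
Conditions: NaBH4, MeOH, 0 °C
Reagents that add atoms: none
Why: Borohydride reduction of an aryl aldehyde to the benzylic alcohol is chemoselective and leaves both ethers untouched.

Step 3
Reactants: 3 (2-isopropoxy-5-methoxyphenyl)methanol
Product: 4 2-(chloromethyl)-1-isopropoxy-4-methoxybenzene
Conditions: SOCl2, CH2Cl2, 0 °C to rt (used without storage)
Reagents that add atoms: thionyl chloride, O=S(Cl)Cl
Why: Chlorodehydroxylation of an electron-rich benzylic alcohol with thionyl chloride (via the chlorosulfite) is fast at low temperature, and the chloride is preferred to the bromide because it gives less Wurtz coupling in the following magnesium insertion.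

Step 4
Reactants: 4 2-(chloromethyl)-1-isopropoxy-4-methoxybenzene; 5 dimethyl squarate
Product: 7 4-hydroxy-4-(2-isopropoxy-5-methoxybenzyl)-2,3-dimethoxycyclobut-2-en-1-one (racemic), via benzylic Grignard reagent 6 (not isolated)
Conditions: Mg (I2-activated), Et2O, 0 °C, slow addition of 4; then into 5, THF, −78 °C; pH 7 buffer
Reagents that add atoms: none
Why: Grignard formation followed by 1,2-addition to one of the two equivalent carbonyl groups of dimethyl squarate at −78 °C is the standard entry to 4-substituted 4-hydroxycyclobutenones, slow addition of the chloride to excess magnesium and inverse addition to the squarate limiting homocoupling and double addition.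

Step 5
Reactants: 7 4-hydroxy-4-(2-isopropoxy-5-methoxybenzyl)-2,3-dimethoxycyclobut-2-en-1-one
Product: 8 3-(2-isopropoxy-5-methoxybenzyl)-4-methoxycyclobut-3-ene-1,2-dione
Conditions: conc. HCl (cat.), wet CH2Cl2, rt
Reagents that add atoms: water, O
Why: Acid-catalysed allylic transposition with hydrolysis (ionisation of the tertiary carbinol to a methoxy-stabilised cyclobutenyl cation, capture by water at the enol ether carbon and loss of methanol) is the established conversion of squarate adducts into 3-substituted 4-alkoxycyclobutene-1,2-diones.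

Step 6
Reactants: 8 3-(2-isopropoxy-5-methoxybenzyl)-4-methoxycyclobut-3-ene-1,2-dione; 9 methyl vinyl ether
Product: 12 2-(2-isopropoxy-5-methoxybenzyl)-3,4-dimethoxy-4-(1-methoxyvinyl)cyclobut-2-en-1-one (racemic), via 1-methoxyvinyllithium 10 (not isolated), via lithium alkoxide 11 (not isolated)
Conditions: 9, t-BuLi, THF, −78 to 0 °C; then 8, THF, −78 °C; then MeOTf, −78 to 0 °C; NaHCO3 work-up, Et3N-deactivated silica
Reagents that add atoms: methyl trifluoromethanesulfonate, COS(=O)(=O)C(F)(F)F
Why: α-Lithiation of methyl vinyl ether gives an acyl anion equivalent that should add 1,2 to the more electrophilic, ketone-like carbonyl (the one attached to the methoxy-bearing alkene carbon, the other being a vinylogous ester), and trapping the lithium alkoxide with methyl triflate in the same flask is a known O-alkylation in squarate chemistry that fixes the future C6 oxygen as a methyl ether.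

Step 7
Reactants: 12 2-(2-isopropoxy-5-methoxybenzyl)-3,4-dimethoxy-4-(1-methoxyvinyl)cyclobut-2-en-1-one
Product: 15 2-(2-isopropoxy-5-methoxybenzyl)-3,4,5-trimethoxyphenol, via dienylketene 13 (not isolated), via cyclohexadienone 14 (not isolated)
Conditions: toluene (degassed, dilute), 110 °C, base-washed glassware
Reagents that add atoms: none
Why: Heating should open the strained ring by a thermal conrotatory 4π electrocyclic cleavage of the bond between the carbonyl carbon and the quaternary carbon, giving the (Z)-dienylketene 13 in which the former C4 methoxy group has turned outward and the methoxyvinyl group inward, next to the ketene. A thermal disrotatory 6π electrocyclisation then bonds the ketene carbon (future C8a) to the vinyl CH2 (future C4a), which closes ring A as the cyclohexa-2,4-dienone 14, and enolisation to the aromatic phenol 15 makes the sequence irreversible. The closest known reaction type is the Moore rearrangement of squarate-derived 4-alkenyl-4-alkoxy- and 4-alkenyl-4-hydroxycyclobutenones to highly oxygenated phenols and hydroquinone ethers. No stereocentre is formed and the racemic quaternary centre of 12 disappears. The step needs outward rotation of the donor at C4, which the methoxy group secures as oxygen donors do in such openings, and a single substituent order around the new ring, which is already fixed in 12 by the order of the two carbonyl additions (C8a, C8, C7, C6 from the squarate carbons; C5 and C4a from the vinyl ether). Because the C4 oxygen is a methyl ether, the C6 oxygen arrives methylated and the C8a hydroxyl is the only free phenol, with C4a the only unsubstituted ring position.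

Step 8
Reactants: 15 2-(2-isopropoxy-5-methoxybenzyl)-3,4,5-trimethoxyphenol
Product: 17 1-[2-hydroxy-3-(2-isopropoxy-5-methoxybenzyl)-4,5,6-trimethoxyphenyl]ethan-1-one, via difluoroboron chelate 16 (not isolated)
Conditions: Ac2O, BF3·OEt2, CH2Cl2, 0 °C to rt; then MeOH/H2O, 50 °C
Reagents that add atoms: acetic anhydride, CC(=O)OC(C)=O
Why: Friedel–Crafts acetylation (O-acylation and Fries-type migration under BF3) can only occur at the single unsubstituted position of the very electron-rich ring A, ortho to the free hydroxyl, where formation of the difluoroboron chelate drives the reaction, while the far less activated benzyl arene and the isopropyl ether should be spared at room temperature.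

Step 9
Reactants: 17 1-[2-hydroxy-3-(2-isopropoxy-5-methoxybenzyl)-4,5,6-trimethoxyphenyl]ethan-1-one
Product: 19 8-(2-isopropoxy-5-methoxybenzyl)-5,6,7-trimethoxy-4H-chromen-4-one, via enaminone 18 (not isolated)
Conditions: Me2NCH(OMe)2, toluene, 95 °C; then conc. HCl, CH2Cl2, rt
Reagents that add atoms: N,N-dimethylformamide dimethyl acetal, COC(OC)N(C)C
Why: Condensation of the methyl ketone with the amide acetal gives the enaminone, and acid-promoted 6-endo addition of the phenol to the β-carbon with loss of dimethylamine is the standard enaminone route to 2,3-unsubstituted chromones, here forming O1–C2 and C2–C3 of ring C.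

Step 10
Reactants: 19 8-(2-isopropoxy-5-methoxybenzyl)-5,6,7-trimethoxy-4H-chromen-4-one; 20 phenylboronic acid
Product: 21 (2S)-8-(2-isopropoxy-5-methoxybenzyl)-5,6,7-trimethoxy-2-phenyl-2,3-dihydro-4H-chromen-4-one
Conditions: [RhOH(cod)]2 (cat.), (S)-MeO-F12-BIPHEP, toluene/H2O, 30 °C, no added base
Reagents that add atoms: none
Why: Rhodium-catalysed asymmetric 1,4-addition of an arylboronic acid (Hayashi–Miyaura reaction), a known route from chromones to flavanones, proceeds by transmetalation to a phenylrhodium species that inserts the C2=C3 bond from the face left open by the chiral bisphosphine, which sets C2 as S, and hydrolysis of the rhodium enolate under base-free conditions should prevent ring opening of the product.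

Step 11
Reactants: 21 (2S)-8-(2-isopropoxy-5-methoxybenzyl)-5,6,7-trimethoxy-2-phenyl-2,3-dihydro-4H-chromen-4-one
Product: 22 (2S)-5-hydroxy-8-(2-hydroxy-5-methoxybenzyl)-6,7-dimethoxy-2-phenyl-2,3-dihydro-4H-chromen-4-one (CNP0191546.1)
Conditions: BCl3, CH2Cl2, −78 to 0 °C; then MeOH/H2O
Reagents that add atoms: none
Why: Lewis acid ether cleavage with BCl3 removes the secondary isopropyl group and, through chelation to the C4 carbonyl, only the peri C5 methyl ether, leaving the C6, C7 and benzyl-arene methyl ethers intact below 0 °C, and the non-basic medium should leave the C2 stereocentre untouched.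

**Compound list**

1 | 2-hydroxy-5-methoxybenzaldehyde | COc1ccc(O)c(C=O)c1 | starting material
2 | 2-isopropoxy-5-methoxybenzaldehyde | COc1ccc(OC(C)C)c(C=O)c1 | intermediate
3 | (2-isopropoxy-5-methoxyphenyl)methanol | COc1ccc(OC(C)C)c(CO)c1 | intermediate
4 | 2-(chloromethyl)-1-isopropoxy-4-methoxybenzene | COc1ccc(OC(C)C)c(CCl)c1 | intermediate
5 | dimethyl squarate (3,4-dimethoxycyclobut-3-ene-1,2-dione) | COC1=C(OC)C(=O)C1=O | starting material
6 | (2-isopropoxy-5-methoxybenzyl)magnesium chloride | COc1ccc(OC(C)C)c(C[Mg]Cl)c1 | intermediate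
7 | 4-hydroxy-4-(2-isopropoxy-5-methoxybenzyl)-2,3-dimethoxycyclobut-2-en-1-one (racemic) | COC1=C(OC)C(O)(Cc2cc(OC)ccc2OC(C)C)C1=O | intermediate
8 | 3-(2-isopropoxy-5-methoxybenzyl)-4-methoxycyclobut-3-ene-1,2-dione | COC1=C(Cc2cc(OC)ccc2OC(C)C)C(=O)C1=O | intermediate
9 | methyl vinyl ether | COC=C | starting material
10 | 1-methoxyvinyllithium | [Li]C(=C)OC | intermediate
11 | lithium 3-(2-isopropoxy-5-methoxybenzyl)-2-methoxy-1-(1-methoxyvinyl)-4-oxocyclobut-2-en-1-olate (racemic) | [Li]OC1(C(=C)OC)C(OC)=C(Cc2cc(OC)ccc2OC(C)C)C1=O | intermediate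
12 | 2-(2-isopropoxy-5-methoxybenzyl)-3,4-dimethoxy-4-(1-methoxyvinyl)cyclobut-2-en-1-one (racemic) | COC(=C)C1(OC)C(OC)=C(Cc2cc(OC)ccc2OC(C)C)C1=O | intermediate
13 | (3Z)-2-(2-isopropoxy-5-methoxybenzyl)-3,4,5-trimethoxyhexa-1,3,5-trien-1-one (dienylketene) | O=C=C(Cc1cc(OC)ccc1OC(C)C)/C(OC)=C(OC)\C(OC)=C | intermediate
14 | 2-(2-isopropoxy-5-methoxybenzyl)-3,4,5-trimethoxycyclohexa-2,4-dien-1-one | O=C1CC(OC)=C(OC)C(OC)=C1Cc1cc(OC)ccc1OC(C)C | intermediate
15 | 2-(2-isopropoxy-5-methoxybenzyl)-3,4,5-trimethoxyphenol | COc1ccc(OC(C)C)c(Cc2c(O)cc(OC)c(OC)c2OC)c1 | intermediate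
16 | O,O-difluoroboron chelate of ketone 17 (2,2-difluoro-4-methyl-1,3,2-benzodioxaborinine form) | CC1=[O+][B-](F)(F)Oc2c(Cc3cc(OC)ccc3OC(C)C)c(OC)c(OC)c(OC)c12 | intermediate
17 | 1-[2-hydroxy-3-(2-isopropoxy-5-methoxybenzyl)-4,5,6-trimethoxyphenyl]ethan-1-one | CC(=O)c1c(O)c(Cc2cc(OC)ccc2OC(C)C)c(OC)c(OC)c1OC | intermediate
18 | (2E)-3-(dimethylamino)-1-[2-hydroxy-3-(2-isopropoxy-5-methoxybenzyl)-4,5,6-trimethoxyphenyl]prop-2-en-1-one | CN(C)/C=C/C(=O)c1c(O)c(Cc2cc(OC)ccc2OC(C)C)c(OC)c(OC)c1OC | intermediate
19 | 8-(2-isopropoxy-5-methoxybenzyl)-5,6,7-trimethoxy-4H-chromen-4-one | O=c1ccoc2c(Cc3cc(OC)ccc3OC(C)C)c(OC)c(OC)c(OC)c12 | intermediate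
20 | phenylboronic acid | OB(O)c1ccccc1 | starting material
21 | (2S)-8-(2-isopropoxy-5-methoxybenzyl)-5,6,7-trimethoxy-2-phenyl-2,3-dihydro-4H-chromen-4-one | COc1ccc(OC(C)C)c(Cc2c(OC)c(OC)c(OC)c3c2O[C@H](c2ccccc2)CC3=O)c1 | intermediate
22 | (2S)-5-hydroxy-8-(2-hydroxy-5-methoxybenzyl)-6,7-dimethoxy-2-phenyl-2,3-dihydro-4H-chromen-4-one | COc1ccc(O)c(Cc2c(OC)c(OC)c(O)c3c2O[C@H](c2ccccc2)CC3=O)c1 | target

**Step count**

Total steps: 11. Longest linear sequence: 11 steps (1 to 22); compounds 5, 9 and 20 are commercial and enter directly.

**Steps most likely to fail**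

Step 10. The electron-rich chromone, with a methoxy group peri to the carbonyl and a benzyl group next to O1, may undergo carbometalation so slowly that protodeboronation of the boronic acid wins, or the facial selectivity may be eroded. The fallback sets out from ketone 17 and sets C2 by forming the O1–C2 bond instead of the C2–phenyl bond. Double deprotonation of 17 (LiN(SiMe3)2, THF, −78 °C) and C-acylation with Boc2O should give the β-keto ester tert-butyl 3-[2-hydroxy-3-(2-isopropoxy-5-methoxybenzyl)-4,5,6-trimethoxyphenyl]-3-oxopropanoate F1. Knoevenagel condensation with benzaldehyde (piperidine, AcOH, toluene, molecular sieves) should give the benzylidene β-keto ester tert-butyl 2-[2-hydroxy-3-(2-isopropoxy-5-methoxybenzyl)-4,5,6-trimethoxybenzoyl]-3-phenylprop-2-enoate F2. A cinchona-derived bifunctional thiourea (the quinine- or quinidine-based pseudoenantiomer that gives 2S on a model) should then catalyse the intramolecular oxa-Michael addition of the activated alkene to the flavanone ester tert-butyl (2S)-8-(2-isopropoxy-5-methoxybenzyl)-5,6,7-trimethoxy-4-oxo-2-phenyl-3,4-dihydro-2H-chromene-3-carboxylate F3. TsOH in toluene at 80 °C cleaves the tert-butyl ester with decarboxylation, and the route is rejoined at 21.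

Step 8. Under boron trifluoride and the acetic acid it liberates, the isopropyl ether may be lost, the electron-rich diarylmethane may be protodebenzylated (retro-Friedel–Crafts), or the reaction may stop at the O-acetate. The fallback sets out from phenol 15 and builds the acetyl group under non-acidic conditions. Magnesium-mediated ortho-formylation (MgCl2, Et3N, paraformaldehyde, MeCN, reflux; Casnati–Skattebøl conditions) should give the salicylaldehyde 2-hydroxy-3-(2-isopropoxy-5-methoxybenzyl)-4,5,6-trimethoxybenzaldehyde F4. Excess MeMgBr (THF, 0 °C) should give the carbinol 2-(1-hydroxyethyl)-6-(2-isopropoxy-5-methoxybenzyl)-3,4,5-trimethoxyphenol F5. MnO2 in CH2Cl2 oxidises the benzylic alcohol, and the route is rejoined at 17.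

Step 6. The basic vinyllithium may abstract a proton from the doubly activated benzylic methylene of 8 instead of adding to the carbonyl, the hindered alkoxide may be methylated incompletely, or methyl triflate may attack the enol ether or the solvent. The fallback sets out from dione 8, separates the two events and lowers the basicity. Reagent 10 is transmetalated with anhydrous CeCl3 (THF, −78 °C) and added as the organocerium. After an NH4Cl quench the carbinol 4-hydroxy-2-(2-isopropoxy-5-methoxybenzyl)-3-methoxy-4-(1-methoxyvinyl)cyclobut-2-en-1-one F6 is isolated on Et3N-deactivated silica. It is then O-methylated under neutral Purdie conditions (MeI, Ag2O, K2CO3, MeCN, rt), and the route is rejoined at 12.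

**Further compounds**

F1 | step 10 | tert-butyl 3-[2-hydroxy-3-(2-isopropoxy-5-methoxybenzyl)-4,5,6-trimethoxyphenyl]-3-oxopropanoate | CC(C)(C)OC(=O)CC(=O)c1c(O)c(Cc2cc(OC)ccc2OC(C)C)c(OC)c(OC)c1OC
F2 | step 10 | tert-butyl 2-[2-hydroxy-3-(2-isopropoxy-5-methoxybenzyl)-4,5,6-trimethoxybenzoyl]-3-phenylprop-2-enoate (E/Z mixture, geometry lost on cyclisation) | CC(C)(C)OC(=O)C(=Cc1ccccc1)C(=O)c1c(O)c(Cc2cc(OC)ccc2OC(C)C)c(OC)c(OC)c1OC
F3 | step 10 | tert-butyl (2S)-8-(2-isopropoxy-5-methoxybenzyl)-5,6,7-trimethoxy-4-oxo-2-phenyl-3,4-dihydro-2H-chromene-3-carboxylate (C3 epimerisable) | COc1ccc(OC(C)C)c(Cc2c(OC)c(OC)c(OC)c3c2O[C@H](c2ccccc2)C(C(=O)OC(C)(C)C)C3=O)c1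
F4 | step 8 | 2-hydroxy-3-(2-isopropoxy-5-methoxybenzyl)-4,5,6-trimethoxybenzaldehyde | O=Cc1c(O)c(Cc2cc(OC)ccc2OC(C)C)c(OC)c(OC)c1OC
F5 | step 8 | 2-(1-hydroxyethyl)-6-(2-isopropoxy-5-methoxybenzyl)-3,4,5-trimethoxyphenol (racemic) | CC(O)c1c(O)c(Cc2cc(OC)ccc2OC(C)C)c(OC)c(OC)c1OC
F6 | step 6 | 4-hydroxy-2-(2-isopropoxy-5-methoxybenzyl)-3-methoxy-4-(1-methoxyvinyl)cyclobut-2-en-1-one (racemic) | COC(=C)C1(O)C(OC)=C(Cc2cc(OC)ccc2OC(C)C)C1=O
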